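**Plan**
- Retrosynthesis: first the O13 acetate and O8 senecioate, then the C1–C2 acyl–alkyl bond of the ten-membered ring, then the butenolide at C6–C7 and O–C12. This leaves a bromo epoxy aldehyde (C2–C6) and a thioester enol triflate (C7–C13 plus C1).
- Forward order of rings: oxirane (Sharpless epoxidation), then butenolide (Ni/Cr alkenyl triflate–aldehyde coupling with lactonization), then the ten-membered carbocycle by Pd-catalysed closure of a C2 alkylzinc onto the C1 thioester. The two esters go on last.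
- Enabling feature: C1 is the only trigonal, non-stereogenic atom of the carbocycle and has a CH2 neighbour (C2), so the ring can be closed there as a ketone. The cis-oxirane at C4–C5 (C3 and C6 syn) and the flat furanone at C6–C7 fold the chain so that C2 lies near C1.
- Stereochemistry: C4/C5 from reagent-controlled epoxidation of a Z-allylic alcohol; C6 from Felkin–Anh addition to the cis-epoxy aldehyde; C8 from (R)-5-(hydroxymethyl)butyrolactone; C10 from trans-selective methylation of that lactone.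

Key step: step 15

Remark: C1–C13 are germacrane positions (C1 ketone, C4/C5 oxirane, C6 lactone carbinol, C7=C11 butenolide alkene, C8 ester carbinol, C10 methyl-bearing carbon, C12 lactone carbonyl, C13 CH2O); ester 16 is assumed to be purchasable (otherwise one silylation of methyl 3-hydroxypropanoate).

**Route**

Step 1
Reactants: 1 4-bromobut-1-yne
Product: 3 methyl 5-bromopent-2-ynoate, via lithium acetylide 2 (not isolated)
Conditions: n-BuLi, THF, −78 °C; ClCO2Me, −78 → 0 °C
Reagents that add atoms: methyl chloroformate, COC(=O)Cl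
Why: C-acylation of a lithium acetylide with a chloroformate; the primary bromide is inert at −78 °C.

Step 2
Reactants: 3 methyl 5-bromopent-2-ynoate
Product: 4 methyl (2Z)-5-bromo-3-methylpent-2-enoate
Conditions: Me2CuLi (from MeLi, CuI), THF, −78 °C; MeOH then aq NH4Cl at −78 °C
Reagents that add atoms: lithium dimethylcuprate, [Li+].C[Cu-]C
Why: syn-carbocupration of a 2-alkynoate with cold protonation should place CH2CH2Br cis to CO2Me (Z), the geometry that later makes the oxirane cis.

Step 3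
Reactants: 4 methyl (2Z)-5-bromo-3-methylpent-2-enoate
Product: 5 (2Z)-5-bromo-3-methylpent-2-en-1-ol
Conditions: DIBAL-H, CH2Cl2, −78 °C
Reagents that add atoms: none
Why: 1,2-reduction of an enoate to the allylic alcohol by DIBAL-H, without touching the alkene geometry or the bromide.

Step 4
Reactants: 5 (2Z)-5-bromo-3-methylpent-2-en-1-ol
Product: 6 [(2R,3S)-3-(2-bromoethyl)-3-methyloxiran-2-yl]methanol
Conditions: Ti(OiPr)4 (10 mol %), D-(−)-diethyl tartrate (12 mol %), t-BuOOH, 4 Å MS, CH2Cl2, −20 °C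
Reagents that add atoms: tert-butyl hydroperoxide, CC(C)(C)OO
Why: Sharpless asymmetric epoxidation of a nerol-type Z-allylic alcohol; D-(−)-tartrate should deliver oxygen to the face that gives (2R,3S) (C5 R, C4 S), and the Z alkene fixes C3 and C6 cis on the oxirane.

Step 5
Reactants: 6 [(2R,3S)-3-(2-bromoethyl)-3-methyloxiran-2-yl]methanol
Product: 7 (2S,3S)-3-(2-bromoethyl)-3-methyloxirane-2-carbaldehyde
Conditions: Dess–Martin periodinane, NaHCO3, CH2Cl2, 0 °C
Reagents that add atoms: none
Why: Dess–Martin oxidation of an epoxy alcohol to the cis-epoxy aldehyde under buffered, non-epimerizing conditions (the descriptor at C2 changes only because CHO outranks the ring carbon).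

Step 6
Reactants: 8 (5R)-5-(hydroxymethyl)oxolan-2-one
Product: 9 (5R)-5-[(trityloxy)methyl]oxolan-2-one
Conditions: TrCl, pyridine, DMAP (cat.), CH2Cl2, rt
Reagents that add atoms: trityl chloride, ClC(c1ccccc1)(c1ccccc1)c1ccccc1
Why: tritylation of the primary alcohol gives the bulky C5 substituent that directs the next step.

Step 7
Reactants: 9 (5R)-5-[(trityloxy)methyl]oxolan-2-one
Product: 11 (3S,5R)-3-methyl-5-[(trityloxy)methyl]oxolan-2-one, via lithium enolate 10 (not isolated)
Conditions: LDA, THF, −78 °C; MeI, −78 °C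
Reagents that add atoms: iodomethane, CI
Why: lactone enolate alkylation; MeI should approach anti to the CH2OTr group, giving the trans lactone and so setting C10 (S) relative to C8 (R).

Step 8
Reactants: 11 (3S,5R)-3-methyl-5-[(trityloxy)methyl]oxolan-2-one
Product: 13 S-ethyl (2S,4R)-4-[(tert-butyldimethylsilyl)oxy]-2-methyl-5-(trityloxy)pentanethioate, via hydroxy thioester 12 (not isolated)
Conditions: Me3Al, EtSH, CH2Cl2, 0 °C → rt; then 2,6-lutidine, TBSOTf, −78 → 0 °C, same flask
Reagents that add atoms: ethanethiol, CCS; tert-butyldimethylsilyl triflate, CC(C)(C)[Si](C)(C)OS(=O)(=O)C(F)(F)F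
Why: lactone thiolysis by dimethylaluminium ethanethiolate, with immediate silylation of the freed C8 hydroxyl so that the γ-hydroxy thioester cannot relactonize.

Step 9
Reactants: 13 S-ethyl (2S,4R)-4-[(tert-butyldimethylsilyl)oxy]-2-methyl-5-(trityloxy)pentanethioate
Product: 14 S-ethyl (2S,4R)-4-[(tert-butyldimethylsilyl)oxy]-5-hydroxy-2-methylpentanethioate
Conditions: HCO2H/Et2O (1:1), 0 °C → rt, short contact
Reagents that add atoms: none
Why: acidolysis of a trityl ether, which is far faster than cleavage of the secondary TBS ether or the thioester.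

Step 10
Reactants: 14 S-ethyl (2S,4R)-4-[(tert-butyldimethylsilyl)oxy]-5-hydroxy-2-methylpentanethioate
Product: 15 S-ethyl (2S,4R)-4-[(tert-butyldimethylsilyl)oxy]-2-methyl-5-oxopentanethioate
Conditions: Dess–Martin periodinane, NaHCO3, CH2Cl2, 0 °C
Reagents that add atoms: none
Why: Dess–Martin oxidation to the α-silyloxy aldehyde (C7), used without chromatography.

Step 11
Reactants: 15 S-ethyl (2S,4R)-4-[(tert-butyldimethylsilyl)oxy]-2-methyl-5-oxopentanethioate; 16 methyl 3-[(tert-butyldimethylsilyl)oxy]propanoate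
Product: 18 S-ethyl (2S,4R)-4-[(tert-butyldimethylsilyl)oxy]-6-{[(tert-butyldimethylsilyl)oxy]methyl}-5-hydroxy-7-methoxy-2-methyl-7-oxoheptanethioate (epimers at C5/C6 of this chain), via ester enolate 17 (not isolated)
Conditions: LDA, THF, −78 °C (16); then 15, −78 °C; AcOH quench at −78 °C
Reagents that add atoms: none
Why: lithium ester enolate aldol addition, the aldehyde reacting far faster than the thioester; the two new centres are removed in steps 12–14, so their configuration is irrelevant.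

Step 12
Reactants: 18 aldol adduct
Product: 19 S-ethyl (2S,4R)-4-[(tert-butyldimethylsilyl)oxy]-6-{[(tert-butyldimethylsilyl)oxy]methyl}-7-methoxy-2-methyl-5,7-dioxoheptanethioate
Conditions: Dess–Martin periodinane, NaHCO3, CH2Cl2, rt
Reagents that add atoms: none
Why: Dess–Martin oxidation of the β-hydroxy ester to the α-substituted β-keto ester.

Step 13
Reactants: 19 β-keto ester
Product: 21 methyl (2Z,4R,6S)-4-[(tert-butyldimethylsilyl)oxy]-2-{[(tert-butyldimethylsilyl)oxy]methyl}-7-(ethylsulfanyl)-6-methyl-7-oxo-3-{[(trifluoromethyl)sulfonyl]oxy}hept-2-enoate, via chelated enolate 20 (not isolated)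
Conditions: LiHMDS, THF, −78 °C; Comins' reagent, −78 → 0 °C
Reagents that add atoms: N-(5-chloropyridin-2-yl)bis(trifluoromethanesulfonimide), FC(F)(F)S(=O)(=O)N(c1ccc(Cl)cn1)S(=O)(=O)C(F)(F)F
Why: O-sulfonylation of the lithium-chelated β-keto ester enolate should give the Z enol triflate (OTf cis to CO2Me), the geometry needed for lactonization after C6–C7 bond formation.

Step 14
Reactants: 21 Z enol triflate; 7 (2S,3S)-3-(2-bromoethyl)-3-methyloxirane-2-carbaldehyde
Product: 23 S-ethyl (2S,4R)-4-{(2R)-2-[(2R,3S)-3-(2-bromoethyl)-3-methyloxiran-2-yl]-4-({[tert-butyldimethylsilyl]oxy}methyl)-5-oxo-2,5-dihydrofuran-3-yl}-4-[(tert-butyldimethylsilyl)oxy]-2-methylbutanethioate, via hydroxy enoate 22 (not isolated)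
Conditions: CrCl2 (6 equiv), NiCl2 (2 mol %), DMF–THF, rt; silica gel on work-up
Reagents that add atoms: none
Why: Nozaki–Hiyama–Kishi coupling of an alkenyl triflate with an aldehyde, followed by lactonization of the C6 alkoxide onto the cis CO2Me; addition anti to the oxirane C–O bond (Felkin–Anh/Cornforth) should set 6R, and the silyl ether at C8 and the primary bromide are not activated by Cr(II)/Ni.

Step 15
Reactants: 23 thioester bromide butenolide
Product: 25 (4S,5R,6R,8R,10S)-8,13-bis[(tert-butyldimethylsilyl)oxy]-4,5-epoxy-1-oxogermacr-7(11)-en-12,6-olide (ten-membered ketone with fused butenolide and cis-oxirane), via alkylzinc bromide 24 (not isolated)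
Conditions: Zn dust, LiCl, THF, 45 °C; then syringe-pump addition (12 h) into PdCl2(PPh3)2 (15 mol %), toluene, 45 °C, final 1 mM
Reagents that add atoms: none
Why: Proposed new method: Pd(0) inserts into the C1(acyl)–S bond of the thioester, the tethered primary alkylzinc at C2 transmetalates within the same molecule, and reductive elimination from the eleven-membered acyl(alkyl)palladacycle forms the C1–C2 bond and the ketone. The closest known reaction type is the intermolecular Fukuyama thioester–organozinc ketone synthesis, together with Pd-mediated ring-closing Negishi and Stille couplings. The ten-membered carbocycle closes by acyl substitution at C1 (formally 10-exo-trig), with the oxirane and the butenolide already in place. No stereocentre is created; C10 next to the acyl group should not epimerize because no base is present, and C4, C5, C6 and C8 are remote from the reacting atoms. The step needs ring closure to beat chain growth and the organozinc to spare lactone, oxirane and silyl ethers: slow addition of preformed 24 keeps the acylpalladium dilute, the cis-oxirane and the flat furanone fold the chain so that C2 lies near C1, and alkylzinc halides do not add to esters or open epoxides without copper or strong Lewis acids.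

Step 16
Reactants: 25 bis-silyl macrocycle
Product: 26 (4S,5R,6R,8R,10S)-4,5-epoxy-8,13-dihydroxy-1-oxogermacr-7(11)-en-12,6-olide
Conditions: HF·pyridine, excess pyridine, THF, 0 °C → rt
Reagents that add atoms: none
Why: buffered fluoride desilylation of both TBS ethers; the C8 hydroxyl is trans to C12 across C7=C11 and so cannot translactonize (it may sit reversibly as the C1 hemiketal).

Step 17
Reactants: 26 diol
Product: 27 (4S,5R,6R,8R,10S)-13-acetoxy-4,5-epoxy-8-hydroxy-1-oxogermacr-7(11)-en-12,6-olide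
Conditions: AcCl (1.1 equiv), 2,4,6-collidine, CH2Cl2, −78 °C
Reagents that add atoms: acetyl chloride, CC(=O)Cl
Why: selective acetylation of the primary allylic C13 hydroxyl over the hindered secondary C8 hydroxyl with AcCl/collidine at low temperature.

Step 18
Reactants: 27 C13 acetate
Product: 28 target, (4S,5R,6R,8R,10S)-13-acetoxy-4,5-epoxy-8-[(3-methylbut-2-enoyl)oxy]-1-oxogermacr-7(11)-en-12,6-olide
Conditions: 3-methylbut-2-enoyl chloride, pyridine, DMAP (cat.), CH2Cl2, 0 °C → rt
Reagents that add atoms: 3-methylbut-2-enoyl chloride, CC(C)=CC(=O)Cl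
Why: DMAP-catalysed acylation of the secondary C8 alcohol; pyridine rather than a trialkylamine is used to limit ketene formation and deconjugation of the senecioyl group.

**Compound list**
1 | 4-bromobut-1-yne | C#CCCBr | starting material
2 | lithium 4-bromobut-1-yn-1-ide | [Li]C#CCCBr | intermediate
3 | methyl 5-bromopent-2-ynoate | COC(=O)C#CCCBr | intermediate
4 | methyl (2Z)-5-bromo-3-methylpent-2-enoate | COC(=O)/C=C(/C)CCBr | intermediate
5 | (2Z)-5-bromo-3-methylpent-2-en-1-ol | OC/C=C(/C)CCBr | intermediate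
6 | [(2R,3S)-3-(2-bromoethyl)-3-methyloxiran-2-yl]methanol | OC[C@H]1O[C@@]1(C)CCBr | intermediate
7 | (2S,3S)-3-(2-bromoethyl)-3-methyloxirane-2-carbaldehyde | O=C[C@H]1O[C@@]1(C)CCBr | intermediate
8 | (5R)-5-(hydroxymethyl)oxolan-2-one | OC[C@H]1CCC(=O)O1 | starting material
9 | (5R)-5-[(trityloxy)methyl]oxolan-2-one | C(c1ccccc1)(c2ccccc2)(c3ccccc3)OC[C@H]4CCC(=O)O4 | intermediate
10 | lithium enolate of 9 | C(c1ccccc1)(c2ccccc2)(c3ccccc3)OC[C@H]4CC=C(O[Li])O4 | intermediate
11 | (3S,5R)-3-methyl-5-[(trityloxy)methyl]oxolan-2-one | C(c1ccccc1)(c2ccccc2)(c3ccccc3)OC[C@H]4C[C@H](C)C(=O)O4 | intermediate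
12 | S-ethyl (2S,4R)-4-hydroxy-2-methyl-5-(trityloxy)pentanethioate (present as its aluminium alkoxide) | CCSC(=O)[C@@H](C)C[C@H](COC(c1ccccc1)(c2ccccc2)c3ccccc3)O | intermediate
13 | S-ethyl (2S,4R)-4-[(tert-butyldimethylsilyl)oxy]-2-methyl-5-(trityloxy)pentanethioate | CCSC(=O)[C@@H](C)C[C@H](COC(c1ccccc1)(c2ccccc2)c3ccccc3)O[Si](C)(C)C(C)(C)C | intermediate
14 | S-ethyl (2S,4R)-4-[(tert-butyldimethylsilyl)oxy]-5-hydroxy-2-methylpentanethioate | CCSC(=O)[C@@H](C)C[C@H](CO)O[Si](C)(C)C(C)(C)C | intermediate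
15 | S-ethyl (2S,4R)-4-[(tert-butyldimethylsilyl)oxy]-2-methyl-5-oxopentanethioate | CCSC(=O)[C@@H](C)C[C@H](C=O)O[Si](C)(C)C(C)(C)C | intermediate
16 | methyl 3-[(tert-butyldimethylsilyl)oxy]propanoate | COC(=O)CCO[Si](C)(C)C(C)(C)C | starting material
17 | lithium enolate of 16 | COC(O[Li])=CCO[Si](C)(C)C(C)(C)C | intermediate
18 | S-ethyl (2S,4R)-4-[(tert-butyldimethylsilyl)oxy]-6-{[(tert-butyldimethylsilyl)oxy]methyl}-5-hydroxy-7-methoxy-2-methyl-7-oxoheptanethioate | CCSC(=O)[C@@H](C)C[C@H](C(O)C(CO[Si](C)(C)C(C)(C)C)C(=O)OC)O[Si](C)(C)C(C)(C)C | intermediate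
19 | S-ethyl (2S,4R)-4-[(tert-butyldimethylsilyl)oxy]-6-{[(tert-butyldimethylsilyl)oxy]methyl}-7-methoxy-2-methyl-5,7-dioxoheptanethioate | CCSC(=O)[C@@H](C)C[C@H](C(=O)C(CO[Si](C)(C)C(C)(C)C)C(=O)OC)O[Si](C)(C)C(C)(C)C | intermediate
20 | lithium-chelated Z enolate of 19 | CCSC(=O)[C@@H](C)C[C@H](/C(O[Li])=C(/C(=O)OC)CO[Si](C)(C)C(C)(C)C)O[Si](C)(C)C(C)(C)C | intermediate
21 | methyl (2Z,4R,6S)-4-[(tert-butyldimethylsilyl)oxy]-2-{[(tert-butyldimethylsilyl)oxy]methyl}-7-(ethylsulfanyl)-6-methyl-7-oxo-3-{[(trifluoromethyl)sulfonyl]oxy}hept-2-enoate | CCSC(=O)[C@@H](C)C[C@H](/C(OS(=O)(=O)C(F)(F)F)=C(/C(=O)OC)CO[Si](C)(C)C(C)(C)C)O[Si](C)(C)C(C)(C)C | intermediate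
22 | open-chain hydroxy enoate from addition of the alkenylchromium of 21 to 7 (6R carbinol cis to CO2Me; present as its chromium alkoxide) | CCSC(=O)[C@@H](C)C[C@H](/C([C@@H](O)[C@H]1O[C@@]1(C)CCBr)=C(/C(=O)OC)CO[Si](C)(C)C(C)(C)C)O[Si](C)(C)C(C)(C)C | intermediate
23 | S-ethyl (2S,4R)-4-{(2R)-2-[(2R,3S)-3-(2-bromoethyl)-3-methyloxiran-2-yl]-4-({[tert-butyldimethylsilyl]oxy}methyl)-5-oxo-2,5-dihydrofuran-3-yl}-4-[(tert-butyldimethylsilyl)oxy]-2-methylbutanethioate | CCSC(=O)[C@@H](C)C[C@H](C1=C(CO[Si](C)(C)C(C)(C)C)C(=O)O[C@H]1[C@H]1O[C@@]1(C)CCBr)O[Si](C)(C)C(C)(C)C | intermediate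
24 | alkylzinc bromide of 23 (C2–ZnBr) | CCSC(=O)[C@@H](C)C[C@H](C1=C(CO[Si](C)(C)C(C)(C)C)C(=O)O[C@H]1[C@H]1O[C@@]1(C)CC[Zn]Br)O[Si](C)(C)C(C)(C)C | intermediate
25 | (4S,5R,6R,8R,10S)-8,13-bis[(tert-butyldimethylsilyl)oxy]-4,5-epoxy-1-oxogermacr-7(11)-en-12,6-olide | CC(C)(C)[Si](C)(C)OCC1=C2[C@@H](OC1=O)[C@H]1O[C@@]1(C)CCC(=O)[C@@H](C)C[C@H]2O[Si](C)(C)C(C)(C)C | intermediate
26 | (4S,5R,6R,8R,10S)-4,5-epoxy-8,13-dihydroxy-1-oxogermacr-7(11)-en-12,6-olide | OCC1=C2[C@@H](OC1=O)[C@H]1O[C@@]1(C)CCC(=O)[C@@H](C)C[C@H]2O | intermediate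
27 | (4S,5R,6R,8R,10S)-13-acetoxy-4,5-epoxy-8-hydroxy-1-oxogermacr-7(11)-en-12,6-olide | CC(=O)OCC1=C2[C@@H](OC1=O)[C@H]1O[C@@]1(C)CCC(=O)[C@@H](C)C[C@H]2O | intermediate
28 | (4S,5R,6R,8R,10S)-13-acetoxy-4,5-epoxy-8-[(3-methylbut-2-enoyl)oxy]-1-oxogermacr-7(11)-en-12,6-olide | CC(=O)OCC1=C2[C@@H](OC1=O)[C@H]1O[C@@]1(C)CCC(=O)[C@@H](C)C[C@H]2OC(=O)C=C(C)C | target

**Step count**
Total steps: 18. Longest linear sequence: 13 (8 → 28, steps 6–18); the aldehyde branch (steps 1–5) joins at step 14.

**Steps most likely to fail, with fallbacks**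

Step 15 (Proposed new method). Intermolecular transmetalation may outrun ring closure and give oligomers, or the C–Zn bond may be protonated before it meets the acylpalladium. The fallback closes the same bond by polar addition to an aldehyde. It sets out from 23: Fukuyama reduction of the thioester (Et3SiH, Pd/C, acetone) should give aldehyde F1. An intramolecular Takai–Utimoto chromium Barbier reaction of the primary bromide (CrCl2, cat. cobalt phthalocyanine, LiI, DMF, high dilution) should then give the ten-membered carbinol F2 as a mixture at C1. Dess–Martin oxidation returns to the route at 25.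

Step 14. Oxidative addition and transmetalation of the tetrasubstituted triflate may be too slow beside its reduction, or the facial selectivity at C6 may be poor. The fallback builds the lactone through an allylchromium instead of an alkenylchromium and sets out from 15 and 7. Morita–Baylis–Hillman reaction of 15 with methyl acrylate (DABCO) gives adduct F3, and NBS/Me2S converts it with allylic shift into the (Z)-2-(bromomethyl) enoate F4. CrCl2-mediated Barbier addition of F4 to 7 through its γ-carbon, with lactonization, gives the α-methylene-γ-butyrolactone F5 (C6 again set by Felkin–Anh addition; the C7 centre is lost next). Singlet-oxygen ene reaction (O2, hν, tetraphenylporphyrin), with hydrogen taken from C7 geminal to the carbonyl, moves the alkene to C7=C11 and gives the C13 hydroperoxide F6. PPh3 reduces this to the C13 alcohol F7, and TBSCl/imidazole returns to the route at 23.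

Step 8. The aluminium Lewis acid may strip the trityl ether, or the γ-hydroxy thioester may relactonize before it is silylated. The fallback opens the lactone as a carboxylate and makes the thioester by coupling. It sets out from 11: LiOH (THF–H2O) gives the lithium hydroxy carboxylate F8, and TBSCl/imidazole (DMF) gives the silyl ether silyl ester F9. K2CO3 in aqueous MeOH cleaves only the silyl ester to give acid F10, and EtSH/DCC/DMAP returns to the route at 13.

Further compounds
F1 | step 15 | (2S,4R)-4-{(2R)-2-[(2R,3S)-3-(2-bromoethyl)-3-methyloxiran-2-yl]-4-({[tert-butyldimethylsilyl]oxy}methyl)-5-oxo-2,5-dihydrofuran-3-yl}-4-[(tert-butyldimethylsilyl)oxy]-2-methylbutanal | O=C[C@@H](C)C[C@H](C1=C(CO[Si](C)(C)C(C)(C)C)C(=O)O[C@H]1[C@H]1O[C@@]1(C)CCBr)O[Si](C)(C)C(C)(C)C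
F2 | step 15 | (4S,5R,6R,8R,10S)-8,13-bis[(tert-butyldimethylsilyl)oxy]-4,5-epoxy-1-hydroxygermacr-7(11)-en-12,6-olide (C1 epimers) | CC(C)(C)[Si](C)(C)OCC1=C2[C@@H](OC1=O)[C@H]1O[C@@]1(C)CCC(O)[C@@H](C)C[C@H]2O[Si](C)(C)C(C)(C)C
F3 | step 14 | methyl (4R,6S)-4-[(tert-butyldimethylsilyl)oxy]-7-(ethylsulfanyl)-3-hydroxy-6-methyl-2-methylidene-7-oxoheptanoate (C3 epimers) | CCSC(=O)[C@@H](C)C[C@H](C(O)C(=C)C(=O)OC)O[Si](C)(C)C(C)(C)C
F4 | step 14 | methyl (2Z,4R,6S)-2-(bromomethyl)-4-[(tert-butyldimethylsilyl)oxy]-7-(ethylsulfanyl)-6-methyl-7-oxohept-2-enoate | CCSC(=O)[C@@H](C)C[C@H](/C=C(/C(=O)OC)CBr)O[Si](C)(C)C(C)(C)C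
F5 | step 14 | S-ethyl (2S,4R)-4-{(2R)-2-[(2R,3S)-3-(2-bromoethyl)-3-methyloxiran-2-yl]-4-methylidene-5-oxooxolan-3-yl}-4-[(tert-butyldimethylsilyl)oxy]-2-methylbutanethioate (C3 of the lactone unassigned) | CCSC(=O)[C@@H](C)C[C@H](C1C(=C)C(=O)O[C@H]1[C@H]1O[C@@]1(C)CCBr)O[Si](C)(C)C(C)(C)C
F6 | step 14 | S-ethyl (2S,4R)-4-{(2R)-2-[(2R,3S)-3-(2-bromoethyl)-3-methyloxiran-2-yl]-4-(hydroperoxymethyl)-5-oxo-2,5-dihydrofuran-3-yl}-4-[(tert-butyldimethylsilyl)oxy]-2-methylbutanethioate | CCSC(=O)[C@@H](C)C[C@H](C1=C(COO)C(=O)O[C@H]1[C@H]1O[C@@]1(C)CCBr)O[Si](C)(C)C(C)(C)C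
F7 | step 14 | S-ethyl (2S,4R)-4-{(2R)-2-[(2R,3S)-3-(2-bromoethyl)-3-methyloxiran-2-yl]-4-(hydroxymethyl)-5-oxo-2,5-dihydrofuran-3-yl}-4-[(tert-butyldimethylsilyl)oxy]-2-methylbutanethioate | CCSC(=O)[C@@H](C)C[C@H](C1=C(CO)C(=O)O[C@H]1[C@H]1O[C@@]1(C)CCBr)O[Si](C)(C)C(C)(C)C
F8 | step 8 | lithium (2S,4R)-4-hydroxy-2-methyl-5-(trityloxy)pentanoate | [Li+].[O-]C(=O)[C@@H](C)C[C@H](COC(c1ccccc1)(c2ccccc2)c3ccccc3)O
F9 | step 8 | tert-butyldimethylsilyl (2S,4R)-4-[(tert-butyldimethylsilyl)oxy]-2-methyl-5-(trityloxy)pentanoate | CC(C)(C)[Si](C)(C)OC(=O)[C@@H](C)C[C@H](COC(c1ccccc1)(c2ccccc2)c3ccccc3)O[Si](C)(C)C(C)(C)C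
F10 | step 8 | (2S,4R)-4-[(tert-butyldimethylsilyl)oxy]-2-methyl-5-(trityloxy)pentanoic acid | OC(=O)[C@@H](C)C[C@H](COC(c1ccccc1)(c2ccccc2)c3ccccc3)O[Si](C)(C)C(C)(C)C
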